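## Structural features

Compound 26 contains a single carbocycle, a cyclohex-3-ene (ring atoms C1 to C6), joined through a primary alkyl aryl ether (C2–CH2–O) to O7 of a coumarin (umbelliferone) unit. C1 is quaternary (methyl and a 2-carboxyethyl chain), C2 bears the aryloxymethyl arm, C3 is the methyl-substituted alkene carbon, C4 the alkene CH, C5 bears an isopropenyl group and C6 is the only ring CH2. There are three stereocentres: C1 (R) and C2 (R) are adjacent, and C5 (S) is 1,3 to C1 across C6 and allylic to C4. The carboxyethyl chain, the CH2OAr arm and the isopropenyl group all lie on one face of the ring, the C1 methyl on the other. Fragile elements are the coumarin (an aryl lactone and enoate that does not survive hydride, amide bases or copper hydride), the skipped 1,4-diene (C5–H is doubly allylic), the acid-sensitive isopropenyl group, and C2–H, which is allylic and β to the aryloxy group. The real difficulty is the quaternary centre C1 next to C2 with the two functionalised arms cis, its correlation with the remote C5 centre, and the placement of the trisubstituted alkene exactly at C3=C4 in a ring with no heteroatom handle. The key step exploits the fact that the carbon on C1 can be a carboxyl carbon: the array carboxyl–C1–C2–C3=C4 is then the γ,δ-unsaturated acid retron of a [3,3] shift. Because C4 is tied back to C1 through C5 and C6, the ester oxygen of the precursor sits on C4 and the precursor is a six-membered lactone, so one rearrangement closes the carbocycle, makes C1–C2, sets C1 and C2 relative to C5 and fixes the alkene position.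

## Logic of the disconnections

26 to 24, then 22 + 23. The methyl ester is unmasked last, and before that the bond between the CH2 on C2 and the phenolic oxygen of 23 is cut. The reason is that the coumarin of 23 would not survive the amide base, LiAlH4 and copper hydride used earlier. The gain is that every earlier intermediate carries only a silyl ether at this position. The demand is an etherification at a β-branched primary carbon next to a quaternary centre, and an ester cleavage that leaves the coumarin closed at the end.

22 to 19 + 2 (through 21 and 20), and 19 to 17 (through 18). The propanoate chain is cut between its two CH2 groups, written as the C=C of 20, so that the carbon on C1 becomes a formyl carbon in 19 and, two redox steps earlier, the carboxyl carbon of 17. The reason is that a carboxyl on C1 is exactly what the key step delivers. The gain is that chain building is reduced to an olefination on an aldehyde that cannot epimerise. The demand is a conjugate reduction of 20 that leaves the isopropenyl and ring alkenes alone.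

17 to 13 (key disconnection). The ring bond C1–C2 is cut, a carboxyl oxygen is reconnected to C4, and the C3=C4 double bond moves to C2=C3, now exocyclic to a six-membered lactone. The reason is that this single bond carries the quaternary centre, its neighbour C2 and the alkene position. The gain is that the carbocycle, two stereocentres and the all-cis relation to C5 are replaced by a lactone with two adjacent centres and an (E)-alkene, all of which can be made by acyclic stereocontrol. The demand is a concerted [3,3] shift through the ring-enforced boat transition state, in which the trans relation of the two lactone substituents and the (E)-alkene are translated without leakage.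

13 to 12, then 6 + 10. The lactone C–O bond is cut to the hydroxy ester 12, and 12 is cut at C4–C5 (chain numbering of 12) into the allylboronate 6 and the enal 10. The reason is that the isopropenyl-bearing carbon next to a carbinol is the retron of an allylboration with allylic transposition. The gain is two achiral or racemic fragments of similar size. The demand is a (Z)-configured allylboronate, so that the closed transition state gives the syn relation needed for the trans lactone, and a catalyst that selects one face of 10.

6 to 5, 3, and 1 + 2. The C–B and one C–H bond of 6 are cut to diene 5 (1,4-hydroboration), the α-methyl of 5 is cut to 3 (deconjugative alkylation), and the C2=C3 bond of 3 is cut to 1 and 2. The reason is that the (Z)-trisubstituted allylboronate is defined by the s-cis diene on the metal and by nothing else. The gain is commercial materials in three steps. The demand is regiocontrol in the hydroboration (boron at the terminal CH2) and α- rather than γ- or ε-alkylation of the extended enolate.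

10 to 8 and 7. The formyl oxygen of 10 is removed to the methyl group of 8, and the silyl group to 7. The reason is that allylic oxidation of a prenyl ether is selective for the (E)-methyl group, which gives exactly the alkene geometry that later becomes the C2 configuration. The demand is complete oxidation to the aldehyde without E/Z isomerisation.

## Other disconnections considered

Alternative 1: The first idea is the chiral pool with conjugate addition. The cuts are the C1–CH3 bond and the C3–CH3 bond: conjugate methyl addition to the cyclohexenone A1, drawn from the (S)-carvone series, anti to the isopropenyl group, followed by conversion of the C3 carbonyl into the C3-methyl alkene through a kinetic enol triflate. The isopropenyl centre is bought, and C1 should follow from it. The weaknesses are structural. The methyl group of carvone sits where the CH2O arm must be and its β-carbon needs two new substituents, so A1 itself needs a long preparation. C2 would be set only by protonation next to a quaternary centre whose two substituents (methyl and chain) are sterically alike, so nothing controls the C1/C2 relation. The triflate must also form toward C4 and not toward the epimerisable C2. The chosen plan sets C1 and C2 together in one stereospecific event.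

Alternative 2: A Diels–Alder reaction. The cuts are C1–C2 and C5–C6: methacrolein with the triene A2 would give 19 in one step. The diene that must react carries the conjugating isopropenyl group at one terminus and a methyl on the carbon next to the other; both raise the HOMO coefficient at the CH2O-bearing terminus. That terminus should pair with the CH2 of methacrolein, which puts the quaternary carbon next to C5 and gives the wrong constitutional isomer. A2 also offers a second diene, and exo/endo and enantiofacial control with an α-substituted enal would be needed at the same time. The lactone in the chosen plan acts as a tether that fixes the orientation and supplies the absolute configuration.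

Alternative 3: A route that copies the presumed biogenesis. The acid carbon is reconnected to the isopropenyl carbon to give the bridged ketone A3 (a ring-expanded drimane skeleton). The forward step is α-cleavage beside the CMe2 group (Norrish photolysis and hydration of the ketene, or Beckmann fragmentation of the oxime), which reveals the isopropenyl group and the acid chain together. A3 contains the same three stereocentres plus a bridged seven-membered ring and is harder to make than 26. The coumarin is also the strongest chromophore in A3 and is prone to photodimerisation. The plan gives no simplification.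

Key step: step 8

Assumption: in step 6 the (S)-enantiomer of the phosphoric acid is taken to direct addition to the Si face of 10, by analogy with its sense for simple aldehydes; the carbon α to the ester in 5, 6, 11, 12 and 13 is a mixture of both configurations, which disappears when 13 is enolised in step 8.

## Steps

Step 1
Reactants: 1 3-methylbut-2-enal; 2 trimethyl phosphonoacetate
Product: 3 methyl (2E)-5-methylhexa-2,4-dienoate
Conditions: NaH, THF, 0 to 25 °C
Reagents that add atoms: none
Why: Horner–Wadsworth–Emmons olefination with a stabilised phosphonate anion should give the (2E)-dienoate; no stereocentre is formed.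

Step 2
Reactants: 3 methyl (2E)-5-methylhexa-2,4-dienoate
Product: 5 methyl (2RS,3E)-2,5-dimethylhexa-3,5-dienoate, via lithium trienolate 4 (not isolated)
Conditions: LiN(iPr)2 (commercial solution), DMPU, THF, −78 °C; MeI, −78 to −20 °C
Reagents that add atoms: iodomethane, CI
Why: Deconjugative α-alkylation: the amide base removes a proton from a terminal methyl to give the extended enolate 4, which should be methylated at the α-carbon, moving the diene out of conjugation as the (3E)-3,5-diene; the new α-centre is racemic and is erased in step 8.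

Step 3
Reactants: 5 methyl (2RS,3E)-2,5-dimethylhexa-3,5-dienoate
Product: 6 methyl (2RS,4Z)-2,5-dimethyl-6-(4,4,5,5-tetramethyl-1,3,2-dioxaborolan-2-yl)hex-4-enoate
Conditions: HBpin, Ni(cod)2 (2.5 mol%), PCy3 (2.5 mol%), toluene, 25 °C
Reagents that add atoms: pinacolborane, [H]B1OC(C)(C)C(C)(C)O1
Why: Nickel-catalysed 1,4-hydroboration of a 1,3-diene: the s-cis diene on nickel should take hydrogen at the substituted terminus and boron at the terminal CH2, which leaves the two CH2 groups cis on the new trisubstituted alkene, that is, the (Z)-allylboronate.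

Step 4
Reactants: 7 3-methylbut-2-en-1-ol
Product: 8 tert-butyl[(3-methylbut-2-en-1-yl)oxy]diphenylsilane
Conditions: TBDPSCl, imidazole, CH2Cl2, 0 to 25 °C
Reagents that add atoms: tert-butyl(chloro)diphenylsilane, CC(C)(C)[Si](Cl)(c1ccccc1)c1ccccc1
Why: Standard silylation of a primary alcohol; the tert-butyldiphenylsilyl ether is chosen because it must survive acid, amide base, hydride and heat in steps 5 to 12.

Step 5
Reactants: 8 tert-butyl[(3-methylbut-2-en-1-yl)oxy]diphenylsilane
Product: 10 (2E)-4-[(tert-butyldiphenylsilyl)oxy]-2-methylbut-2-enal, via (2E)-4-[(tert-butyldiphenylsilyl)oxy]-2-methylbut-2-en-1-ol 9 (not isolated)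
Conditions: SeO2 (0.3 equiv), t-BuOOH, CH2Cl2, 0 to 25 °C; then MnO2, CH2Cl2, 25 °C
Reagents that add atoms: selenium dioxide, O=[Se]=O; tert-butyl hydroperoxide, CC(C)(C)OO
Why: Selenium dioxide allylic oxidation (ene reaction then [2,3] shift) is selective for the (E)-methyl group of a trisubstituted alkene, and MnO2 carries the remaining allylic alcohol 9 on to the enal; this (E)-geometry later determines the configuration at C2 of the ring.

Step 6
Reactants: 6 methyl (2RS,4Z)-2,5-dimethyl-6-(4,4,5,5-tetramethyl-1,3,2-dioxaborolan-2-yl)hex-4-enoate; 10 (2E)-4-[(tert-butyldiphenylsilyl)oxy]-2-methylbut-2-enal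
Product: 12 methyl (2RS,4R,5S,6E)-8-[(tert-butyldiphenylsilyl)oxy]-5-hydroxy-2,6-dimethyl-4-(prop-1-en-2-yl)oct-6-enoate, via its O-(pinacolato)boryl ether 11 (not isolated)
Conditions: (S)-TRIP [(S)-3,3′-bis(2,4,6-triisopropylphenyl)-1,1′-binaphthyl-2,2′-diyl hydrogen phosphate] (5 mol%), 4 Å molecular sieves, toluene, −30 °C; aq. NaHCO3 work-up
Reagents that add atoms: none
Why: Chiral phosphoric acid-catalysed allylboration through a closed six-membered chair: the (Z)-γ-substituent is forced axial, so the hydroxyl and the CH2 branch come out syn (4R,5S relative) and the boron-bound carbon becomes the isopropenyl CH2; the catalyst, hydrogen-bonded to a boronate oxygen, should select the Si face of 10 and so set 5S, and the borate 11 is cleaved on work-up.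

Step 7
Reactants: 12 methyl (2RS,4R,5S,6E)-8-[(tert-butyldiphenylsilyl)oxy]-5-hydroxy-2,6-dimethyl-4-(prop-1-en-2-yl)oct-6-enoate
Product: 13 (3RS,5R,6S)-6-{(2E)-4-[(tert-butyldiphenylsilyl)oxy]but-2-en-2-yl}-3-methyl-5-(prop-1-en-2-yl)oxan-2-one
Conditions: PPTS (10 mol%), toluene, 60 °C
Reagents that add atoms: none
Why: Acid-catalysed lactonisation of a δ-hydroxy ester with loss of methanol; no stereocentre is touched, and the syn relation of 12 becomes the trans 5,6-relation of the lactone.

Step 8
Reactants: 13 (3RS,5R,6S)-6-{(2E)-4-[(tert-butyldiphenylsilyl)oxy]but-2-en-2-yl}-3-methyl-5-(prop-1-en-2-yl)oxan-2-one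
Product: 17 (1R,2S,5S)-2-{[(tert-butyldiphenylsilyl)oxy]methyl}-1,3-dimethyl-5-(prop-1-en-2-yl)cyclohex-3-ene-1-carboxylic acid, via lithium enolate 14 (not isolated), via trimethylsilyl ketene acetal 15 (not isolated), via trimethylsilyl ester 16 (not isolated)
Conditions: LiN(iPr)2 (commercial solution), THF, −78 °C; TMSCl/Et3N, −78 to 25 °C; toluene, 110 °C; then 1 M HCl, THF
Reagents that add atoms: none
Why: The amide base removes the single α-hydrogen of 13 (both C3 epimers converge) to give enolate 14, which is O-silylated to the endocyclic ketene acetal 15; on heating, 15 undergoes a concerted suprafacial [3,3] shift in which lactone C3 bonds to the CH terminus of the side-chain alkene while the allylic C6–O1 bond breaks, giving ester 16 and, after hydrolysis, 17. The closest known reaction type is the Ireland–Claisen rearrangement of silyl ketene acetals of 6-alkenyl δ-lactones to cyclohex-3-ene-1-carboxylic acids. The cyclohexene (lactone C3, C4, C5, C6 and the two alkenyl carbons) is closed by this one C–C bond; because the two ends of the pericyclic array are tied by the C4–C5 bridge, the transition state can only be the boat, bicyclo[2.2.2]octane-like one, and the ring-fixed ketene acetal leaves no enolate geometry to control. At ring C1 of 17 the carboxyl is the former lactone carbonyl and stays on the face where the oxygen bridge was, while the methyl points out of the cage. At ring C2 the (E)-geometry of the side chain puts the CH2OSi group on the side away from the C4–C5 bridge, which makes it cis to the carboxyl. Ring C5 is carried over unchanged from 13, and its trans relation to the alkenyl group in 13 becomes a cis relation to the carboxyl; the carbinol centre of 13 is consumed in a C–O to C–C chirality transfer and becomes sp2 C4. The step needs O- rather than C-silylation and a concerted rather than ionised cleavage of the allylic C–O bond; the hindered α-methyl enolate with TMSCl/Et3N favours the first, and the non-polar solvent and pre-organised boat favour the second. Only one [3,3] array exists, since the isopropenyl group is not allylic to oxygen, so chemoselectivity is built in.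

Step 9
Reactants: 17 (1R,2S,5S)-2-{[(tert-butyldiphenylsilyl)oxy]methyl}-1,3-dimethyl-5-(prop-1-en-2-yl)cyclohex-3-ene-1-carboxylic acid
Product: 18 [(1R,2S,5S)-2-{[(tert-butyldiphenylsilyl)oxy]methyl}-1,3-dimethyl-5-(prop-1-en-2-yl)cyclohex-3-en-1-yl]methanol
Conditions: LiAlH4, THF, 0 to 25 °C
Reagents that add atoms: none
Why: Hydride reduction of a hindered carboxylic acid to the primary alcohol; the silyl ether and the isolated alkenes are inert at this temperature and no stereocentre is affected.

Step 10
Reactants: 18 [(1R,2S,5S)-2-{[(tert-butyldiphenylsilyl)oxy]methyl}-1,3-dimethyl-5-(prop-1-en-2-yl)cyclohex-3-en-1-yl]methanol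
Product: 19 (1R,2S,5S)-2-{[(tert-butyldiphenylsilyl)oxy]methyl}-1,3-dimethyl-5-(prop-1-en-2-yl)cyclohex-3-ene-1-carbaldehyde
Conditions: Dess–Martin periodinane, CH2Cl2, 25 °C
Reagents that add atoms: none
Why: Dess–Martin oxidation of a neopentyl-type primary alcohol; the aldehyde has no α-hydrogen and cannot epimerise.

Step 11
Reactants: 19 (1R,2S,5S)-2-{[(tert-butyldiphenylsilyl)oxy]methyl}-1,3-dimethyl-5-(prop-1-en-2-yl)cyclohex-3-ene-1-carbaldehyde; 2 trimethyl phosphonoacetate
Product: 20 methyl (2E)-3-[(1S,2S,5S)-2-{[(tert-butyldiphenylsilyl)oxy]methyl}-1,3-dimethyl-5-(prop-1-en-2-yl)cyclohex-3-en-1-yl]prop-2-enoate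
Conditions: NaH, THF, 0 to 40 °C
Reagents that add atoms: none
Why: Horner–Wadsworth–Emmons olefination of a non-enolisable aldehyde adds the two missing chain carbons as the (E)-enoate; the descriptor at C1 changes only through the priority rules.

Step 12
Reactants: 20 methyl (2E)-3-[(1S,2S,5S)-2-{[(tert-butyldiphenylsilyl)oxy]methyl}-1,3-dimethyl-5-(prop-1-en-2-yl)cyclohex-3-en-1-yl]prop-2-enoate
Product: 21 methyl 3-[(1R,2R,5S)-2-{[(tert-butyldiphenylsilyl)oxy]methyl}-1,3-dimethyl-5-(prop-1-en-2-yl)cyclohex-3-en-1-yl]propanoate
Conditions: [(Ph3P)CuH]6, H2O, toluene, 25 °C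
Reagents that add atoms: none
Why: Copper hydride conjugate reduction delivers hydride only to the electron-poor enoate alkene, so the isopropenyl and ring alkenes, the silyl ether and the stereocentres are untouched.

Step 13
Reactants: 21 methyl 3-[(1R,2R,5S)-2-{[(tert-butyldiphenylsilyl)oxy]methyl}-1,3-dimethyl-5-(prop-1-en-2-yl)cyclohex-3-en-1-yl]propanoate
Product: 22 methyl 3-[(1R,2R,5S)-2-(hydroxymethyl)-1,3-dimethyl-5-(prop-1-en-2-yl)cyclohex-3-en-1-yl]propanoate
Conditions: Bu4NF, AcOH, THF, 0 to 25 °C
Reagents that add atoms: none
Why: Fluoride cleavage of the silyl ether; the acetic acid buffer keeps the liberated alkoxide protonated so that it does not close a seven-membered lactone onto the cis-disposed ester.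

Step 14
Reactants: 22 methyl 3-[(1R,2R,5S)-2-(hydroxymethyl)-1,3-dimethyl-5-(prop-1-en-2-yl)cyclohex-3-en-1-yl]propanoate; 23 7-hydroxy-2H-chromen-2-one (umbelliferone)
Product: 24 methyl 3-[(1R,2R,5S)-1,3-dimethyl-2-{[(2-oxo-2H-chromen-7-yl)oxy]methyl}-5-(prop-1-en-2-yl)cyclohex-3-en-1-yl]propanoate
Conditions: PPh3, DIAD, THF, 0 to 25 °C
Reagents that add atoms: none
Why: Mitsunobu etherification: the acidic phenol of 23 is a competent pronucleophile and displaces the activated primary alcohol by SN2 at a CH2 group, so no stereocentre is involved and the coumarin meets only neutral reagents.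

Step 15
Reactants: 24 methyl 3-[(1R,2R,5S)-1,3-dimethyl-2-{[(2-oxo-2H-chromen-7-yl)oxy]methyl}-5-(prop-1-en-2-yl)cyclohex-3-en-1-yl]propanoate
Product: 26 3-[(1R,2R,5S)-1,3-dimethyl-2-{[(2-oxo-2H-chromen-7-yl)oxy]methyl}-5-(prop-1-en-2-yl)cyclohex-3-en-1-yl]propanoic acid, via the ring-opened trilithium (Z)-2-oxidocinnamate dicarboxylate 25 (not isolated)
Conditions: LiOH, THF/H2O, 25 °C, dark; then 1 M HCl to pH 2
Reagents that add atoms: lithium hydroxide, [Li+].[OH-]
Why: Saponification of the methyl ester; hydroxide also opens the coumarin to the (Z)-configured salt 25, which should close again to the lactone on acidification because the phenol and the acid stay cis as long as light is excluded.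

## Compound list

1 | 3-methylbut-2-enal | CC(C)=CC=O | starting material
2 | trimethyl phosphonoacetate | COC(=O)CP(=O)(OC)OC | starting material
3 | methyl (2E)-5-methylhexa-2,4-dienoate | COC(=O)/C=C/C=C(C)C | intermediate
4 | lithium (3E)-1-methoxy-5-methylhexa-1,3,5-trien-1-olate | COC([O-])=C/C=C/C(C)=C.[Li+] | intermediate (not isolated)
5 | methyl (2RS,3E)-2,5-dimethylhexa-3,5-dienoate | COC(=O)C(C)/C=C/C(C)=C | intermediate
6 | methyl (2RS,4Z)-2,5-dimethyl-6-(4,4,5,5-tetramethyl-1,3,2-dioxaborolan-2-yl)hex-4-enoate | COC(=O)C(C)C/C=C(/C)CB1OC(C)(C)C(C)(C)O1 | intermediate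
7 | 3-methylbut-2-en-1-ol | CC(C)=CCO | starting material
8 | tert-butyl[(3-methylbut-2-en-1-yl)oxy]diphenylsilane | CC(C)=CCO[Si](c1ccccc1)(c1ccccc1)C(C)(C)C | intermediate
9 | (2E)-4-[(tert-butyldiphenylsilyl)oxy]-2-methylbut-2-en-1-ol | OC/C(C)=C/CO[Si](c1ccccc1)(c1ccccc1)C(C)(C)C | intermediate (not isolated)
10 | (2E)-4-[(tert-butyldiphenylsilyl)oxy]-2-methylbut-2-enal | O=C/C(C)=C/CO[Si](c1ccccc1)(c1ccccc1)C(C)(C)C | intermediate
11 | methyl (2RS,4R,5S,6E)-8-[(tert-butyldiphenylsilyl)oxy]-2,6-dimethyl-4-(prop-1-en-2-yl)-5-[(4,4,5,5-tetramethyl-1,3,2-dioxaborolan-2-yl)oxy]oct-6-enoate | COC(=O)C(C)C[C@H](C(C)=C)[C@H](OB1OC(C)(C)C(C)(C)O1)/C(C)=C/CO[Si](c1ccccc1)(c1ccccc1)C(C)(C)C | intermediate (not isolated)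
12 | methyl (2RS,4R,5S,6E)-8-[(tert-butyldiphenylsilyl)oxy]-5-hydroxy-2,6-dimethyl-4-(prop-1-en-2-yl)oct-6-enoate | COC(=O)C(C)C[C@H](C(C)=C)[C@H](O)/C(C)=C/CO[Si](c1ccccc1)(c1ccccc1)C(C)(C)C | intermediate
13 | (3RS,5R,6S)-6-{(2E)-4-[(tert-butyldiphenylsilyl)oxy]but-2-en-2-yl}-3-methyl-5-(prop-1-en-2-yl)oxan-2-one | CC1C[C@H](C(C)=C)[C@H](OC1=O)/C(C)=C/CO[Si](c2ccccc2)(c2ccccc2)C(C)(C)C | intermediate
14 | lithium (2S,3R)-2-{(2E)-4-[(tert-butyldiphenylsilyl)oxy]but-2-en-2-yl}-5-methyl-3-(prop-1-en-2-yl)-3,4-dihydro-2H-pyran-6-olate | CC=1C[C@H](C(C)=C)[C@H](OC=1[O-])/C(C)=C/CO[Si](c2ccccc2)(c2ccccc2)C(C)(C)C.[Li+] | intermediate (not isolated)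
15 | tert-butyl{[(2E)-3-{(2S,3R)-5-methyl-3-(prop-1-en-2-yl)-6-[(trimethylsilyl)oxy]-3,4-dihydro-2H-pyran-2-yl}but-2-en-1-yl]oxy}diphenylsilane | CC=1C[C@H](C(C)=C)[C@H](OC=1O[Si](C)(C)C)/C(C)=C/CO[Si](c2ccccc2)(c2ccccc2)C(C)(C)C | intermediate (not isolated)
16 | trimethylsilyl (1R,2S,5S)-2-{[(tert-butyldiphenylsilyl)oxy]methyl}-1,3-dimethyl-5-(prop-1-en-2-yl)cyclohex-3-ene-1-carboxylate | C=C(C)[C@@H]1C=C(C)[C@H](CO[Si](c2ccccc2)(c2ccccc2)C(C)(C)C)[C@](C)(C(=O)O[Si](C)(C)C)C1 | intermediate (not isolated)
17 | (1R,2S,5S)-2-{[(tert-butyldiphenylsilyl)oxy]methyl}-1,3-dimethyl-5-(prop-1-en-2-yl)cyclohex-3-ene-1-carboxylic acid | C=C(C)[C@@H]1C=C(C)[C@H](CO[Si](c2ccccc2)(c2ccccc2)C(C)(C)C)[C@](C)(C(=O)O)C1 | intermediate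
18 | [(1R,2S,5S)-2-{[(tert-butyldiphenylsilyl)oxy]methyl}-1,3-dimethyl-5-(prop-1-en-2-yl)cyclohex-3-en-1-yl]methanol | C=C(C)[C@@H]1C=C(C)[C@H](CO[Si](c2ccccc2)(c2ccccc2)C(C)(C)C)[C@](C)(CO)C1 | intermediate
19 | (1R,2S,5S)-2-{[(tert-butyldiphenylsilyl)oxy]methyl}-1,3-dimethyl-5-(prop-1-en-2-yl)cyclohex-3-ene-1-carbaldehyde | C=C(C)[C@@H]1C=C(C)[C@H](CO[Si](c2ccccc2)(c2ccccc2)C(C)(C)C)[C@](C)(C=O)C1 | intermediate
20 | methyl (2E)-3-[(1S,2S,5S)-2-{[(tert-butyldiphenylsilyl)oxy]methyl}-1,3-dimethyl-5-(prop-1-en-2-yl)cyclohex-3-en-1-yl]prop-2-enoate | C=C(C)[C@@H]1C=C(C)[C@H](CO[Si](c2ccccc2)(c2ccccc2)C(C)(C)C)[C@](C)(/C=C/C(=O)OC)C1 | intermediate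
21 | methyl 3-[(1R,2R,5S)-2-{[(tert-butyldiphenylsilyl)oxy]methyl}-1,3-dimethyl-5-(prop-1-en-2-yl)cyclohex-3-en-1-yl]propanoate | C=C(C)[C@@H]1C=C(C)[C@H](CO[Si](c2ccccc2)(c2ccccc2)C(C)(C)C)[C@](C)(CCC(=O)OC)C1 | intermediate
22 | methyl 3-[(1R,2R,5S)-2-(hydroxymethyl)-1,3-dimethyl-5-(prop-1-en-2-yl)cyclohex-3-en-1-yl]propanoate | C=C(C)[C@@H]1C=C(C)[C@H](CO)[C@](C)(CCC(=O)OC)C1 | intermediate
23 | 7-hydroxy-2H-chromen-2-one (umbelliferone) | Oc1ccc2ccc(=O)oc2c1 | starting material
24 | methyl 3-[(1R,2R,5S)-1,3-dimethyl-2-{[(2-oxo-2H-chromen-7-yl)oxy]methyl}-5-(prop-1-en-2-yl)cyclohex-3-en-1-yl]propanoate | C=C(C)[C@@H]1C=C(C)[C@H](COc2ccc3ccc(=O)oc3c2)[C@](C)(CCC(=O)OC)C1 | intermediate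
25 | trilithium salt of the coumarin-opened form of 26: (2Z)-3-[4-(alkoxy)-2-oxidophenyl]prop-2-enoate with the propanoate also as carboxylate, ring configuration as in 26 | C=C(C)[C@@H]1C=C(C)[C@H](COc2ccc(/C=C\C(=O)[O-])c([O-])c2)[C@](C)(CCC(=O)[O-])C1.[Li+].[Li+].[Li+] | intermediate (not isolated)
26 | 3-[(1R,2R,5S)-1,3-dimethyl-2-{[(2-oxo-2H-chromen-7-yl)oxy]methyl}-5-(prop-1-en-2-yl)cyclohex-3-en-1-yl]propanoic acid (CNP0301632.1) | C=C(C)[C@@H]1C=C(C)[C@H](COc2ccc3ccc(=O)oc3c2)[C@](C)(CCC(=O)O)C1 | target

## Step count and least certain steps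

Total step count: 15. Longest linear sequence: 13 steps (steps 1 to 3 and 6 to 15, from 3-methylbut-2-enal); the aldehyde branch (steps 4 and 5) joins at step 6.

Step 8 (key step). What may go wrong: ionisation of the allylic C–O bond of the ketene acetal before the concerted shift (loss of stereospecificity or elimination to a dienoic acid), C-silylation or incomplete enolisation of the hindered α-methine, or slow bond formation between two congested termini at 110 °C. Fallback: move the rearrangement to the neutral enol ether level, which needs neither enolisation nor silylation and delivers the aldehyde oxidation state directly. It sets out from 13: reduction with i-Bu2AlH at −78 °C gives the lactol (3RS,5R,6S)-6-{(2E)-4-[(tert-butyldiphenylsilyl)oxy]but-2-en-2-yl}-3-methyl-5-(prop-1-en-2-yl)oxan-2-ol F1; dehydration (MsCl, Et3N) gives the cyclic enol ether tert-butyl{[(2E)-3-{(2S,3R)-5-methyl-3-(prop-1-en-2-yl)-3,4-dihydro-2H-pyran-2-yl}but-2-en-1-yl]oxy}diphenylsilane F2; thermal Claisen rearrangement of F2 (base-washed sealed tube, toluene, about 210 °C) should pass through the same boat transition state and come back to the route at 19, so that steps 9 and 10 are not needed.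

Step 6. What may go wrong: slow addition of the hindered trisubstituted allylboronate, so that the uncatalysed background reaction erodes enantioselectivity, or poor facial selectivity of the catalyst with an α-branched enal.

Step 3. What may go wrong: migration of the diene into conjugation with the ester under nickel hydride conditions, or incomplete Z-selectivity, which would leak into the anti diastereomer in step 6. Fallback: replace the boron branch by chromium chemistry and correct the carbinol configuration afterwards. Methyl propanoate (LiN(iPr)2, THF, −78 °C) is alkylated with commercial (E)-1,4-dibromo-2-methylbut-2-ene at its less hindered CH2Br to give methyl (2RS,4E)-6-bromo-2,5-dimethylhex-4-enoate F3. The fallback then sets out from 10: an asymmetric Nozaki–Hiyama–Kishi allylation (CrCl2, chiral bis(oxazoline) ligand, THF), which is anti-selective whatever the allyl geometry, should give methyl (2RS,4R,5R,6E)-8-[(tert-butyldiphenylsilyl)oxy]-5-hydroxy-2,6-dimethyl-4-(prop-1-en-2-yl)oct-6-enoate F4; LiOH gives the acid (2RS,4R,5R,6E)-8-[(tert-butyldiphenylsilyl)oxy]-5-hydroxy-2,6-dimethyl-4-(prop-1-en-2-yl)oct-6-enoic acid F5; Mitsunobu lactonisation (PPh3, DIAD, toluene, 0 °C) closes the ring with inversion at the carbinol carbon and comes back to the route at 13.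

Step 14. What may go wrong: slow SN2 displacement at the β-branched CH2 next to the quaternary centre, so that the activated alcohol is diverted into elimination or into lactonisation onto the ester. Fallback: form the other C–O bond instead, which avoids backside attack at the hindered carbon. It sets out from 22: palladium-catalysed C–O coupling with commercial 7-bromo-2H-chromen-2-one (Pd2(dba)3, a bulky biaryl di-tert-butylphosphine, Cs2CO3, toluene, 80 °C) should give 24 directly, where it rejoins the route; no new compound is made (F0).

## Further compounds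

F1 | step 8 | (3RS,5R,6S)-6-{(2E)-4-[(tert-butyldiphenylsilyl)oxy]but-2-en-2-yl}-3-methyl-5-(prop-1-en-2-yl)oxan-2-ol | CC1C[C@H](C(C)=C)[C@H](OC1O)/C(C)=C/CO[Si](c2ccccc2)(c2ccccc2)C(C)(C)C
F2 | step 8 | tert-butyl{[(2E)-3-{(2S,3R)-5-methyl-3-(prop-1-en-2-yl)-3,4-dihydro-2H-pyran-2-yl}but-2-en-1-yl]oxy}diphenylsilane | CC=1C[C@H](C(C)=C)[C@H](OC=1)/C(C)=C/CO[Si](c2ccccc2)(c2ccccc2)C(C)(C)C
F3 | step 3 | methyl (2RS,4E)-6-bromo-2,5-dimethylhex-4-enoate | COC(=O)C(C)C/C=C(\C)CBr
F4 | step 3 | methyl (2RS,4R,5R,6E)-8-[(tert-butyldiphenylsilyl)oxy]-5-hydroxy-2,6-dimethyl-4-(prop-1-en-2-yl)oct-6-enoate | COC(=O)C(C)C[C@H](C(C)=C)[C@@H](O)/C(C)=C/CO[Si](c1ccccc1)(c1ccccc1)C(C)(C)C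
F5 | step 3 | (2RS,4R,5R,6E)-8-[(tert-butyldiphenylsilyl)oxy]-5-hydroxy-2,6-dimethyl-4-(prop-1-en-2-yl)oct-6-enoic acid | OC(=O)C(C)C[C@H](C(C)=C)[C@@H](O)/C(C)=C/CO[Si](c1ccccc1)(c1ccccc1)C(C)(C)C
F0 | step 14 | none | none
A1 | alternative 1 | methyl 3-[(5S)-2-{[(tert-butyldiphenylsilyl)oxy]methyl}-3-oxo-5-(prop-1-en-2-yl)cyclohex-1-en-1-yl]propanoate | COC(=O)CCC1=C(CO[Si](c2ccccc2)(c2ccccc2)C(C)(C)C)C(=O)C[C@@H](C(C)=C)C1
A2 | alternative 2 | tert-butyl{[(2E,4E)-3,6-dimethylhepta-2,4,6-trien-1-yl]oxy}diphenylsilane | C=C(C)/C=C/C(C)=C/CO[Si](c1ccccc1)(c1ccccc1)C(C)(C)C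
A3 | alternative 3 | 7-{[(1S,6R,7R)-2,2,6,8-tetramethyl-3-oxobicyclo[4.3.1]dec-8-en-7-yl]methoxy}-2H-chromen-2-one | CC2(C)[C@@H]1C=C(C)[C@H](COc3ccc4ccc(=O)oc4c3)[C@](C)(CCC2=O)C1
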